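We cannot integrate a rate law for this flask, since nobody has given us one, but we can count.

| setting | grey | blue | flask |
|---|---|---|---|
| starting material | 0.80 M | 0.80 M | 0.80 M |
| free catalyst | 0.18 mol% | 0.29 mol% | 0.13 mol% |
| remark | run made earlier | run made earlier |  |
| time |  |  | 4.0 d |

| run | time / d | product / % | starting material / % |
|---|---|---|---|
| grey | 0.333 | 24 | 79 |
| grey | 0.833 | 45 | 51 |
| grey | 1.67 | 74 | 23 |
| grey | 2.50 | 87 | 8 |
| blue | 0.208 | 16 | 78 |
| blue | 0.417 | 35 | 64 |
| blue | 1.04 | 74 | 26 |
| blue | 2.50 | 96 | 1 |

(scatter of a reading: 2 percentage points)



1. product present at 4.0 d, in percent of the starting material charged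
2. starting material present at 4.0 d, in percent of the starting material charged

Each turn of the catalyst consumes starting material, so at this one charge we expect the fraction left to follow loading times time. The grey run had lost about half of its charge by 0.833 d. The halving count, the flask's loading times time over grey's loading times that time, is therefore 3.47.

Is one number enough? Grey at 1.67 d and blue at 1.04 d have equal counts, and they read 23% and 26% of starting material. An earlier matched pair reads 79% and 78%, although its product readings, 24% and 16%, differ by more than the scatter. Pure halving, the pseudo-first-order picture, gives 12.5% at grey's last reading, but 8% was read. We therefore commit to 9.02% of starting material left, perhaps somewhat less, and 91.0% of product.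

The forecast, calling the rate “nearly first order in catalyst”, gave 5.5% of starting material and 91% of product.

The flask gives 6.92% of starting material and 93.1% of product.

    starting material + free catalyst → catalyst intermediate A (k = 35.0 L mol⁻¹ h⁻¹)
    catalyst intermediate A ⇌ catalyst intermediate B (K = 1.36, k = 82.7 h⁻¹)
    catalyst intermediate B → free catalyst + product (k = 88.9 h⁻¹)

Our count lies 2.1 percentage points above the flask's starting material, the forecast 1.4 points below it. In this flask, free catalyst was the resting state, 57.8% of the catalyst at 0.400 d and 94.2% at 4.00 d, while the making of catalyst intermediate A, its change to catalyst intermediate B and the release of product each reached the midpoint of their turnover up to 4.0 d at 1.19 d.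

For the same flask read at 25 h, the count is 0.903, which leaves 53.5%. The computed flask holds 58.2% of starting material.

The readings were generated by integration on assumed constants; noise was put on by code.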